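**Retrosynthetic overview**
1. Target 25 ⇒ 18: the three ester C–O bonds and two hydroxyl-directed ketone reductions (C7, then C9) lead back to 13-hydroxylongipin-2-ene-1,7,9-trione 18.
2. 18 ⇒ β-lactone 17 ⇒ gem-dimethyl acid 16: the seven-membered ring is closed by C-acylation (C7–C8 bond); the key disconnection is the C13–O bond, made by a ligand-controlled β-C–H lactonization that also fixes quaternary C6.
3. 16 ⇒ 14 ⇒ diazoketone 11: enone oxygen by allylic C–H oxidation; cyclobutane by Wolff contraction of a bicyclo[3.2.1]octenone; C15 by enolate methylation.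
4. 11 ⇒ cyclopentanone 8 ⇒ 1 + 2 + allyl iodide + isopropenyl Grignard: cyclohexene by ring-closing metathesis; two anti additions relay the single stereocentre of 1.
5. Ring order: cyclopentane (bought, later contracted) → cyclohexene → cyclobutane → cycloheptane.

Assumption: 1 is bought as the bulk prostaglandin intermediate, and the ligand enantiomer in step 9 is fixed by a small screen (the seven-membered ring lies on a near-mirror plane of the core, so the substrate cannot choose between the two C6 methyls).
Names use longipinane numbering: C1 enone carbonyl, C2=C3 (methyl C12 on C3), C4/C11 cyclobutane CH, C5 cyclobutane CH bearing C6, C6 quaternary (C13, C14), C7–C9, C10 quaternary cyclobutane carbon (methyl C15).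

**Route**

Step 1
Reactants: 1 (R)-4-(tert-butyldimethylsilyloxy)cyclopent-2-en-1-one; 2 tert-butyl 2-methylpropanoate
Product: 5 tert-butyl 2-[(1S,2R,5R)-5-(tert-butyldimethylsilyloxy)-3-oxo-2-(prop-2-en-1-yl)cyclopentyl]-2-methylpropanoate, via lithium ester enolate 3 (not isolated), via Michael-adduct lithium enolate 4 (not isolated)
Conditions: LiN(iPr)2, THF, −78 °C; then 1, −78 °C; then allyl iodide, DMPU, −78 to −30 °C
Reagents that add atoms: allyl iodide, C=CCI; lithium diisopropylamide, CC(C)N([Li])C(C)C (lithium stays in 3 and 4 only)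
Why: Tandem Michael addition–enolate alkylation (three-component coupling of the prostaglandin type): the hindered ester enolate adds 1,4 anti to the silyloxy group and the ketone enolate is allylated anti to the new neighbour, giving the all-trans ketone.

Step 2
Reactants: 5 all-trans silyloxy ketone
Product: 6 tert-butyl 2-methyl-2-[(1S,5R)-4-oxo-5-(prop-2-en-1-yl)cyclopent-2-en-1-yl]propanoate
Conditions: DBU, CH2Cl2, 0 °C
Reagents that add atoms: none
Why: E1cB elimination of the β-silyloxy group moves the enone to the other side of the ring (chirality transfer), leaving the two carbon-bearing stereocentres trans.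

Step 3
Reactants: 6 trans-4,5-disubstituted cyclopentenone
Product: 8 tert-butyl 2-methyl-2-[(1S,2R,5R)-3-oxo-2-(prop-2-en-1-yl)-5-(prop-1-en-2-yl)cyclopentyl]propanoate, via trimethylsilyl enol ether 7 (not isolated)
Conditions: CH2=C(CH3)MgBr, CuBr·SMe2 (10 mol%), Me3SiCl, THF, −78 to −40 °C; then 0.5 M HCl, 0 °C
Reagents that add atoms: isopropenylmagnesium bromide, CC(=C)[Mg]Br; chlorotrimethylsilane, C[Si](C)(C)Cl (atoms stay in 7 only)
Why: Copper-catalysed conjugate addition of the Grignard reagent anti to the adjacent tert-alkyl group sets the third ring stereocentre (allyl and isopropenyl cis-1,3, both trans to the side chain).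

Step 4
Reactants: 8 all-trans cyclopentanone
Product: 9 tert-butyl 2-methyl-2-(2-methyl-6-oxobicyclo[3.2.1]oct-2-en-8-yl)propanoate (C8 side chain syn to the C6–C7 bridge)
Conditions: second-generation Grubbs catalyst RuCl2(=CHPh)(PCy3)(H2IMes) (5 mol%), CH2Cl2 (5 mM), 40 °C
Reagents that add atoms: none
Why: Ring-closing metathesis of the cis-1,3 allyl and isopropenyl groups closes the trisubstituted cyclohexene; no stereocentre changes.

Step 5
Reactants: 9 bicyclo[3.2.1]octenone
Product: 11 tert-butyl 2-(7-diazo-2-methyl-6-oxobicyclo[3.2.1]oct-2-en-8-yl)-2-methylpropanoate, via trifluoroacetyl ketone 10 (not isolated)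
Conditions: LiN(SiMe3)2, THF, −78 °C; CF3CO2CH2CF3; then CH3SO2N3, Et3N, H2O, MeCN, rt
Reagents that add atoms: 2,2,2-trifluoroethyl trifluoroacetate, O=C(OCC(F)(F)F)C(F)(F)F (atoms stay in 10 only); methanesulfonyl azide, CS(=O)(=O)N=[N+]=[N-]
Why: Danheiser detrifluoroacetylative (Regitz-type) diazo transfer; the ketone can enolise only toward the CH2 because its other α-carbon is a bridgehead.

Step 6
Reactants: 11 α-diazoketone
Product: 14 tert-butyl 2-(6-acetyl-2,6-dimethylbicyclo[3.1.1]hept-2-en-7-yl)-2-methylpropanoate, via ketene 12 (not isolated), via lithium enolate 13 (not isolated)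
Conditions: hν (365 nm), THF, −78 °C; then MeLi (1.1 equiv), −78 °C; then MeI, DMPU, −78 to 0 °C
Reagents that add atoms: methyllithium, [Li]C; iodomethane, CI
Why: Photochemical Wolff rearrangement contracts the two-carbon bridge to the cyclobutane, MeLi turns the ketene into a regiodefined enolate, and MeI must attack the face syn to the alkene bridge because the other face is blocked by the 1,3-diaxial tert-alkyl group on C7, which sets quaternary C10 with acetyl and side chain cis.

Step 7
Reactants: 14 methyl ketone with pinene-type alkene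
Product: 15 tert-butyl 2-(6-acetyl-4,6-dimethyl-2-oxobicyclo[3.1.1]hept-3-en-7-yl)-2-methylpropanoate
Conditions: Rh2(C6H10NO)4 (dirhodium tetracaprolactamate, 1 mol%), t-BuOOH (70% aq, 5 equiv), K2CO3, CH2Cl2, rt
Reagents that add atoms: tert-butyl hydroperoxide, CC(C)(C)OO
Why: Radical allylic C–H oxidation at the only allylic methylene gives the verbenone-type enone (the α-pinene to verbenone pattern); no stereocentre is touched.

Step 8
Reactants: 15 enone tert-butyl ester
Product: 16 2-(6-acetyl-4,6-dimethyl-2-oxobicyclo[3.1.1]hept-3-en-7-yl)-2-methylpropanoic acid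
Conditions: CF3CO2H/CH2Cl2 (1:4), 0 °C
Reagents that add atoms: none
Why: Acidolysis of the tert-butyl ester (loss of isobutylene); the enone deactivates the alkene, so the cyclobutane survives brief cold acid.

Step 9
Reactants: 16 gem-dimethyl acid
Product: 17 3-(6-acetyl-4,6-dimethyl-2-oxobicyclo[3.1.1]hept-3-en-7-yl)-3-methyloxetan-2-one (β-lactone; C13 oxidised, C6 configured as in the SMILES)
Conditions: Pd(CH3CN)2Cl2 (10 mol%), 3-acetamido-4,4-dimethylpentanoic acid (20 mol%, enantiomer giving 17), CsHCO3, t-BuOOH (70% aq, 2 equiv), (CF3)2CHOH, 60 °C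
Reagents that add atoms: none
Why: Proposed new method: carboxylate-directed, ligand-assisted concerted metalation–deprotonation of one β-methyl by divalent palladium gives a five-membered palladacycle, t-BuOOH oxidises it to tetravalent palladium and C–O reductive elimination closes the β-lactone; the chiral mono-protected β-amino acid ligand, not the substrate, selects which methyl reacts and so sets quaternary C6; the closest known chemistry is the palladium-catalysed β-C(sp3)–H lactonization of α,α-dialkyl acids with achiral β-amino acid ligands together with enantioselective gem-dimethyl C–H arylation using chiral amino acid ligands.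

Step 10
Reactants: 17 β-lactone methyl ketone
Product: 18 13-hydroxylongipin-2-ene-1,7,9-trione
Conditions: LiN(SiMe3)2 (2.2 equiv), THF, −78 to −20 °C
Reagents that add atoms: none
Why: Intramolecular Claisen-type C-acylation: the kinetic enolate of the methyl ketone attacks the strained lactone carbonyl held 1,3-diaxial to it on the cyclobutane, closing the seven-membered ring and releasing the C13 alkoxide; deprotonation of the β-diketone makes it irreversible.

Step 11
Reactants: 18 hydroxy trione
Product: 19 7,13-dihydroxylongipin-2-ene-1,9-dione (7-OH trans to the CH2OH arm)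
Conditions: Me4NBH(OAc)3 (1.1 equiv), MeCN/AcOH (1:1), −30 °C
Reagents that add atoms: none
Why: Saksena–Evans hydroxyl-directed reduction: the primary alcohol binds boron and delivers hydride to the adjacent C7 ketone from the face of the CH2O arm, setting C7; with one equivalent of hydride and no directing group nearby, the C9 and C1 ketones stay.

Step 12
Reactants: 19 diol dione; 20 angelic acid ((Z)-2-methylbut-2-enoic acid)
Product: 22 13-angeloyloxy-7-hydroxylongipin-2-ene-1,9-dione, via mixed anhydride 21 (not isolated)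
Conditions: 20, 2,4,6-trichlorobenzoyl chloride, Et3N, toluene, rt; then 19, DMAP (0.2 equiv), 0 °C
Reagents that add atoms: 2,4,6-trichlorobenzoyl chloride, O=C(Cl)c1c(Cl)cc(Cl)cc1Cl (atoms stay in 21 only)
Why: Yamaguchi esterification through the mixed anhydride, the usual way to make angelates without Z to E isomerisation; the primary alcohol reacts far faster than the neopentyl secondary one.

Step 13
Reactants: 22 β-hydroxy ketone
Product: 23 7-acetoxy-13-angeloyloxy-9-hydroxylongipin-2-en-1-one (7,9-anti)
Conditions: CH3CHO (5 equiv), SmI2 (0.3 equiv), THF, −10 °C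
Reagents that add atoms: acetaldehyde, CC=O
Why: Evans–Tishchenko reaction: the samarium-bound hemiacetal on O7 transfers hydride intramolecularly to the C9 ketone, giving the 1,3-anti C9 alcohol and leaving the acetate on O7 in one operation.

Step 14
Reactants: 23 C9 alcohol; 24 3-methylbut-2-enoyl chloride
Product: 25 target CNP0179010.1
Conditions: pyridine, DMAP, CH2Cl2, 0 °C to rt
Reagents that add atoms: none
Why: DMAP-catalysed acylation of the last, hindered secondary alcohol; pyridine in place of a trialkylamine avoids vinylketene formation and deconjugation of the senecioate.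

**Compound list**
1 | (R)-4-(tert-butyldimethylsilyloxy)cyclopent-2-en-1-one | O=C1C=C[C@H](O[Si](C)(C)C(C)(C)C)C1 | starting material
2 | tert-butyl 2-methylpropanoate | CC(C)C(=O)OC(C)(C)C | starting material
3 | lithium enolate of 2 | CC(C)=C(O[Li])OC(C)(C)C | intermediate
4 | lithium enolate of the Michael adduct (side chain trans to OTBS) | [Li]OC1=C[C@@H](C(C)(C)C(=O)OC(C)(C)C)[C@H](O[Si](C)(C)C(C)(C)C)C1 | intermediate
5 | tert-butyl 2-[(1S,2R,5R)-5-(tert-butyldimethylsilyloxy)-3-oxo-2-(prop-2-en-1-yl)cyclopentyl]-2-methylpropanoate | O=C1[C@H](CC=C)[C@@H](C(C)(C)C(=O)OC(C)(C)C)[C@H](O[Si](C)(C)C(C)(C)C)C1 | intermediate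
6 | tert-butyl 2-methyl-2-[(1S,5R)-4-oxo-5-(prop-2-en-1-yl)cyclopent-2-en-1-yl]propanoate | O=C1C=C[C@H](C(C)(C)C(=O)OC(C)(C)C)[C@H]1CC=C | intermediate
7 | trimethylsilyl enol ether of 8 | C[Si](C)(C)OC1=C[C@@H](C(C)=C)[C@H](C(C)(C)C(=O)OC(C)(C)C)[C@H]1CC=C | intermediate
8 | tert-butyl 2-methyl-2-[(1S,2R,5R)-3-oxo-2-(prop-2-en-1-yl)-5-(prop-1-en-2-yl)cyclopentyl]propanoate | O=C1[C@H](CC=C)[C@@H](C(C)(C)C(=O)OC(C)(C)C)[C@H](C(C)=C)C1 | intermediate
9 | tert-butyl 2-methyl-2-(2-methyl-6-oxobicyclo[3.2.1]oct-2-en-8-yl)propanoate, side chain syn to the C6–C7 bridge | O=C1C[C@H]2C(C)=CC[C@@H]1[C@H]2C(C)(C)C(=O)OC(C)(C)C | intermediate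
10 | 7-trifluoroacetyl derivative of 9 | O=C1C(C(=O)C(F)(F)F)[C@H]2C(C)=CC[C@@H]1[C@H]2C(C)(C)C(=O)OC(C)(C)C | intermediate
11 | tert-butyl 2-(7-diazo-2-methyl-6-oxobicyclo[3.2.1]oct-2-en-8-yl)-2-methylpropanoate | O=C1C(=[N+]=[N-])[C@H]2C(C)=CC[C@@H]1[C@H]2C(C)(C)C(=O)OC(C)(C)C | intermediate
12 | ketene, tert-butyl 2-methyl-2-[2-methyl-6-(oxomethylidene)bicyclo[3.1.1]hept-2-en-7-yl]propanoate | O=C=C1[C@H]2C(C)=CC[C@@H]1[C@H]2C(C)(C)C(=O)OC(C)(C)C | intermediate
13 | lithium enolate from 12 and MeLi | CC(O[Li])=C1[C@H]2C(C)=CC[C@@H]1[C@H]2C(C)(C)C(=O)OC(C)(C)C | intermediate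
14 | tert-butyl 2-(6-acetyl-2,6-dimethylbicyclo[3.1.1]hept-2-en-7-yl)-2-methylpropanoate (acetyl and side chain on the cyclobutane face away from the alkene bridge, 6-methyl syn to it) | CC(=O)[C@]1(C)[C@H]2C(C)=CC[C@@H]1[C@H]2C(C)(C)C(=O)OC(C)(C)C | intermediate
15 | tert-butyl 2-(6-acetyl-4,6-dimethyl-2-oxobicyclo[3.1.1]hept-3-en-7-yl)-2-methylpropanoate | CC(=O)[C@]1(C)[C@H]2C(C)=CC(=O)[C@@H]1[C@H]2C(C)(C)C(=O)OC(C)(C)C | intermediate
16 | 2-(6-acetyl-4,6-dimethyl-2-oxobicyclo[3.1.1]hept-3-en-7-yl)-2-methylpropanoic acid | CC(=O)[C@]1(C)[C@H]2C(C)=CC(=O)[C@@H]1[C@H]2C(C)(C)C(O)=O | intermediate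
17 | 3-(6-acetyl-4,6-dimethyl-2-oxobicyclo[3.1.1]hept-3-en-7-yl)-3-methyloxetan-2-one | CC(=O)[C@]1(C)[C@H]2C(C)=CC(=O)[C@@H]1[C@H]2[C@@]3(C)COC3=O | intermediate
18 | 13-hydroxylongipin-2-ene-1,7,9-trione | OC[C@]1(C)[C@@H]2[C@H]3C(=O)C=C(C)[C@@H]2[C@@]3(C)C(=O)CC1=O | intermediate
19 | 7,13-dihydroxylongipin-2-ene-1,9-dione | OC[C@]1(C)[C@@H]2[C@H]3C(=O)C=C(C)[C@@H]2[C@@]3(C)C(=O)C[C@H]1O | intermediate
20 | angelic acid, (Z)-2-methylbut-2-enoic acid | C/C=C(/C)C(O)=O | starting material
21 | angelic 2,4,6-trichlorobenzoic anhydride | C/C=C(/C)C(=O)OC(=O)c1c(Cl)cc(Cl)cc1Cl | intermediate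
22 | 13-angeloyloxy-7-hydroxylongipin-2-ene-1,9-dione | C/C=C(/C)C(=O)OC[C@]1(C)[C@@H]2[C@H]3C(=O)C=C(C)[C@@H]2[C@@]3(C)C(=O)C[C@H]1O | intermediate
23 | 7-acetoxy-13-angeloyloxy-9-hydroxylongipin-2-en-1-one | C/C=C(/C)C(=O)OC[C@]1(C)[C@@H]2[C@H]3C(=O)C=C(C)[C@@H]2[C@@]3(C)[C@H](O)C[C@H]1OC(C)=O | intermediate
24 | 3-methylbut-2-enoyl chloride (senecioyl chloride) | CC(C)=CC(Cl)=O | starting material
25 | CNP0179010.1, 7-acetoxy-13-angeloyloxy-9-(3-methylbut-2-enoyloxy)longipin-2-en-1-one | C/C=C(/C)C(=O)OC[C@]1(C)[C@@H]2[C@H]3C(=O)C=C(C)[C@@H]2[C@@]3(C)[C@H](OC(=O)C=C(C)C)C[C@H]1OC(C)=O | target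

**Step count and risks**
Total steps: 14. Longest linear sequence: 14 steps from 1 (2, 20 and 24 are bought and enter directly).

Step 6 (one-pot Wolff contraction, ketene to enolate, quaternary methylation). The ketene may dimerise before MeLi is added, and the methylation must occur on a hindered face. The fallback sets out from 11 and returns at 14. Photolysis of 11 in THF containing N,O-dimethylhydroxylamine traps the ketene as it forms and gives the ring-contracted Weinreb amide F1 as an epimer mixture. LiN(iPr)2 then MeI methylates the amide enolate under the same facial control to give the quaternary Weinreb amide F2. MeLi then converts F2 into 14.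

Step 9 (the new ligand-controlled lactonization). Methyl selection may be poor, or the enone may suffer under peroxide. The fallback sets out from 16 and returns at 17, using a covalently bound auxiliary and known chemistry. The acid chloride of 16 is condensed with the required enantiomer of tert-leucinol to give the hydroxy amide F3, and MsCl/Et3N cyclises it to the 4-tert-butyl oxazoline F4. Pd(OAc)2 with MeCO3tBu and Ac2O at 65 °C acetoxylates one β-methyl diastereoselectively under control of the oxazoline stereocentre, giving the acetoxymethyl oxazoline F5; the auxiliary enantiomer that picks the correct methyl is chosen by trial. Aqueous HCl then LiOH removes auxiliary and acetate to give the β-hydroxy acid F6, and PhSO2Cl in pyridine closes F6 to 17.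

Step 10 (seven-membered ring by acyl transfer from the β-lactone). The enolate may instead attack intermolecularly, or the vinylogous enone position may be deprotonated. The fallback sets out from 17 and returns at 18. K2CO3 in MeOH opens the lactone to the β-hydroxy methyl ester F7. LiN(SiMe3)2 (3.3 equiv, THF, −78 to 0 °C) then effects an ordinary Claisen condensation of the methyl ketone enolate onto the methyl ester, driven by deprotonation of the β-diketone, and acidic work-up gives 18.

**Further compounds**
F1 | step 6 | ring-contracted Weinreb amide (epimers at the amide-bearing carbon) | CON(C)C(=O)C1[C@H]2C(C)=CC[C@@H]1[C@H]2C(C)(C)C(=O)OC(C)(C)C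
F2 | step 6 | quaternary (6-methyl) Weinreb amide | CON(C)C(=O)[C@]1(C)[C@H]2C(C)=CC[C@@H]1[C@H]2C(C)(C)C(=O)OC(C)(C)C
F3 | step 9 | tert-leucinol hydroxy amide of 16 (auxiliary stereocentre left unspecified in the SMILES of F3–F5) | CC(=O)[C@]1(C)[C@H]2C(C)=CC(=O)[C@@H]1[C@H]2C(C)(C)C(=O)NC(C(C)(C)C)CO
F4 | step 9 | 4-tert-butyl oxazoline | CC(=O)[C@]1(C)[C@H]2C(C)=CC(=O)[C@@H]1[C@H]2C(C)(C)C3=NC(C(C)(C)C)CO3
F5 | step 9 | acetoxymethyl oxazoline | CC(=O)[C@]1(C)[C@H]2C(C)=CC(=O)[C@@H]1[C@H]2[C@@](C)(COC(C)=O)C3=NC(C(C)(C)C)CO3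
F6 | step 9 | β-hydroxy acid | CC(=O)[C@]1(C)[C@H]2C(C)=CC(=O)[C@@H]1[C@H]2[C@@](C)(CO)C(O)=O
F7 | step 10 | β-hydroxy methyl ester | CC(=O)[C@]1(C)[C@H]2C(C)=CC(=O)[C@@H]1[C@H]2[C@@](C)(CO)C(=O)OC
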